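**Target:** 5,7-dihydroxy-6-[(2S)-2-hydroxy-3-methylbut-3-en-1-yl]-3-(4-hydroxyphenyl)-4H-chromen-4-one. The single stereocentre is (S) (priorities O > isopropenyl > CH2Ar > H).

## Retrosynthetic overview

1. Target ⇐ its tris-MOM ether; the (S)-carbinol ⇐ the isopropenyl ketone, reduced by a ketoreductase (biocatalytic asymmetric reduction).
2. Isopropenyl ketone ⇐ arylacetaldehyde + isopropenylmagnesium bromide, then oxidation; aldehyde ⇐ oxidative cleavage of a 6-allyl group.
3. 6-Allyl ⇐ aromatic Claisen rearrangement of the 5-O-allyl ether of 7,4′-di-O-MOM genistein (C-4a is blocked, so only C-6 is open ortho to O-5).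
4. Genistein ⇐ deoxybenzoin + one carbon from DMF ⇐ phloroglucinol + 4-hydroxyphenylacetic acid.
5. Ring order: rings A and B are bought as benzenes; ring C (the pyranone) is the only ring made, in step 2, before any side-chain work.

Assumption: a commercial NADPH-dependent ketoreductase panel is at hand, and the enzyme used in step 10 is the panel member that gives the (S)-alcohol (chiral HPLC against the racemate from step 8).

## Route

**Step 1**
Reactants: 1 phloroglucinol (benzene-1,3,5-triol); 2 4-hydroxyphenylacetic acid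
Product: 3 2-(4-hydroxyphenyl)-1-(2,4,6-trihydroxyphenyl)ethan-1-one
Conditions: BF3·OEt2 (as solvent), 85 °C; then H2O
Reagents that add atoms: none
Why: Friedel–Crafts (Houben–Hoesch-type) C-acylation of the symmetrical, very electron-rich triol, which can give only one mono-ketone and is shielded from a second acylation as its BF2 chelate.

**Step 2**
Reactants: 3 2-(4-hydroxyphenyl)-1-(2,4,6-trihydroxyphenyl)ethan-1-one
Product: 5 genistein (5,7-dihydroxy-3-(4-hydroxyphenyl)-4H-chromen-4-one), via enaminone 4 (not isolated)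
Conditions: DMF, BF3·OEt2, MsCl, 50→80 °C; then H2O
Reagents that add atoms: N,N-dimethylformamide, CN(C)C=O (gives C-2)
Why: Vilsmeier-type aminomethylenation of the activated CH2 followed by O-cyclisation with loss of Me2NH closes ring C, and because the two ortho hydroxyls of 3 are equivalent only one isoflavone can form.

**Step 3**
Reactants: 5 genistein
Product: 6 5-hydroxy-7-(methoxymethoxy)-3-[4-(methoxymethoxy)phenyl]-4H-chromen-4-one
Conditions: MOMCl (2.3 equiv), iPr2NEt, CH2Cl2/DMF, 0 °C→rt
Reagents that add atoms: chloromethyl methyl ether (MOMCl), COCCl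
Why: Williamson-type O-alkylation of the two unchelated phenols (7-OH, 4′-OH), while the 5-OH is held in a hydrogen bond to C-4=O and does not react with an amine base at room temperature.

**Step 4**
Reactants: 6 5-hydroxy-7-(methoxymethoxy)-3-[4-(methoxymethoxy)phenyl]-4H-chromen-4-one; 7 allyl bromide
Product: 8 5-(allyloxy)-7-(methoxymethoxy)-3-[4-(methoxymethoxy)phenyl]-4H-chromen-4-one
Conditions: K2CO3, DMF, 60 °C
Reagents that add atoms: none
Why: Williamson etherification of the only remaining hydroxyl, forced by carbonate in a dipolar aprotic solvent with a reactive allylic halide.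

**Step 5**
Reactants: 8 5-(allyloxy)-7-(methoxymethoxy)-3-[4-(methoxymethoxy)phenyl]-4H-chromen-4-one
Product: 10 6-allyl-5-hydroxy-7-(methoxymethoxy)-3-[4-(methoxymethoxy)phenyl]-4H-chromen-4-one, via dienone 9 (not isolated)
Conditions: PhNEt2, 200 °C, Ar, sealed vessel
Reagents that add atoms: none
Why: Aromatic Claisen rearrangement ([3,3]-sigmatropic shift) delivers the allyl group to C-6, the only free ortho position of O-5, and tautomerisation of the dienone fixes this regiochemistry.

**Step 6**
Reactants: 10 6-allyl-5-hydroxy-7-(methoxymethoxy)-3-[4-(methoxymethoxy)phenyl]-4H-chromen-4-one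
Product: 11 6-allyl-5,7-bis(methoxymethoxy)-3-[4-(methoxymethoxy)phenyl]-4H-chromen-4-one
Conditions: NaH, MOMCl, DMF, 0 °C→rt
Reagents that add atoms: chloromethyl methyl ether (MOMCl), COCCl
Why: MOM protection of the chelated phenol through its sodium phenoxide, needed so that the later aldehyde and enone have no free ortho hydroxyl to cyclise onto.

**Step 7**
Reactants: 11 6-allyl-5,7-bis(methoxymethoxy)-3-[4-(methoxymethoxy)phenyl]-4H-chromen-4-one
Product: 13 2-{5,7-bis(methoxymethoxy)-3-[4-(methoxymethoxy)phenyl]-4-oxo-4H-chromen-6-yl}acetaldehyde, via diol 12 (not isolated)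
Conditions: OsO4 (2 mol%), NaIO4 (4 equiv), 2,6-lutidine, 1,4-dioxane/H2O 3:1, rt
Reagents that add atoms: osmium tetroxide (OsO4), O=[Os](=O)(=O)=O (delivers the new oxygen); sodium periodate (NaIO4), [Na+].[O-]I(=O)(=O)=O (re-oxidant that restores it)
Why: Lemieux–Johnson oxidation, in which OsO4 dihydroxylates the terminal alkene much faster than the electron-poor chromone C2=C3 bond and NaIO4 cleaves the diol, with 2,6-lutidine holding back over-oxidation.

**Step 8**
Reactants: 13 2-{5,7-bis(methoxymethoxy)-3-[4-(methoxymethoxy)phenyl]-4-oxo-4H-chromen-6-yl}acetaldehyde; 14 isopropenylmagnesium bromide (CH2=C(CH3)MgBr)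
Product: 15 rac-6-(2-hydroxy-3-methylbut-3-en-1-yl)-5,7-bis(methoxymethoxy)-3-[4-(methoxymethoxy)phenyl]-4H-chromen-4-one
Conditions: THF, −78 °C; then H2O
Reagents that add atoms: none
Why: Grignard 1,2-addition to the aldehyde, which at −78 °C is far more electrophilic than the vinylogous-ester carbonyl of the chromone; the carbinol forms as a racemate and is erased in the next step.

**Step 9**
Reactants: 15 rac-6-(2-hydroxy-3-methylbut-3-en-1-yl)-5,7-bis(methoxymethoxy)-3-[4-(methoxymethoxy)phenyl]-4H-chromen-4-one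
Product: 16 5,7-bis(methoxymethoxy)-3-[4-(methoxymethoxy)phenyl]-6-(3-methyl-2-oxobut-3-en-1-yl)-4H-chromen-4-one
Conditions: Dess–Martin periodinane, pyridine, CH2Cl2, 0 °C→rt
Reagents that add atoms: none
Why: Dess–Martin oxidation of the secondary allylic alcohol under buffered conditions gives the prochiral isopropenyl ketone without touching the MOM ethers or the alkene.

**Step 10**
Reactants: 16 5,7-bis(methoxymethoxy)-3-[4-(methoxymethoxy)phenyl]-6-(3-methyl-2-oxobut-3-en-1-yl)-4H-chromen-4-one
Product: 17 6-[(2S)-2-hydroxy-3-methylbut-3-en-1-yl]-5,7-bis(methoxymethoxy)-3-[4-(methoxymethoxy)phenyl]-4H-chromen-4-one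
Conditions: ketoreductase (NADPH-dependent, anti-Prelog type), NADP+ (cat.), iPrOH, KH2PO4/K2HPO4 buffer pH 7.0, DMSO (15% v/v), 30 °C
Reagents that add atoms: none
Why: Biocatalytic asymmetric carbonyl reduction by a ketoreductase (alcohol dehydrogenase class, NADPH recycled from iPrOH) delivers hydride to the Re face of the ketone (O > isopropenyl > CH2Ar) and so sets the (S)-carbinol, while the C=C bond and the chromone carbonyl are not substrates.

**Step 11**
Reactants: 17 6-[(2S)-2-hydroxy-3-methylbut-3-en-1-yl]-5,7-bis(methoxymethoxy)-3-[4-(methoxymethoxy)phenyl]-4H-chromen-4-one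
Product: 18 5,7-dihydroxy-6-[(2S)-2-hydroxy-3-methylbut-3-en-1-yl]-3-(4-hydroxyphenyl)-4H-chromen-4-one
Conditions: HCl (1 M), MeOH/THF, 40 °C, stopped at full conversion
Reagents that add atoms: none
Why: Acid-catalysed acetal (MOM) methanolysis frees the three phenols, and the isopropenyl carbinol tolerates dilute acid because protonating its alkene or ionising its hydroxyl would place positive charge next to an oxygen-bearing carbon, so the stereocentre is untouched.

## Compound list

1 | phloroglucinol (benzene-1,3,5-triol) | Oc1cc(O)cc(O)c1 | starting material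
2 | 4-hydroxyphenylacetic acid | OC(=O)Cc1ccc(O)cc1 | starting material
3 | 2-(4-hydroxyphenyl)-1-(2,4,6-trihydroxyphenyl)ethan-1-one | O=C(Cc1ccc(O)cc1)c1c(O)cc(O)cc1O | intermediate
4 | 3-(dimethylamino)-2-(4-hydroxyphenyl)-1-(2,4,6-trihydroxyphenyl)prop-2-en-1-one (enaminone) | CN(C)C=C(c1ccc(O)cc1)C(=O)c1c(O)cc(O)cc1O | intermediate (not isolated)
5 | genistein, 5,7-dihydroxy-3-(4-hydroxyphenyl)-4H-chromen-4-one | Oc1cc(O)c2c(c1)occ(-c1ccc(O)cc1)c2=O | intermediate
6 | 5-hydroxy-7-(methoxymethoxy)-3-[4-(methoxymethoxy)phenyl]-4H-chromen-4-one | COCOc1cc(O)c2c(c1)occ(-c1ccc(OCOC)cc1)c2=O | intermediate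
7 | allyl bromide (3-bromoprop-1-ene) | C=CCBr | starting material
8 | 5-(allyloxy)-7-(methoxymethoxy)-3-[4-(methoxymethoxy)phenyl]-4H-chromen-4-one | C=CCOc1cc(OCOC)cc2occ(-c3ccc(OCOC)cc3)c(=O)c12 | intermediate
9 | 6-allyl-7-(methoxymethoxy)-3-[4-(methoxymethoxy)phenyl]chromene-4,5(6H)-dione (dienone, racemic at C-6) | C=CCC1C(OCOC)=CC2=C(C1=O)C(=O)C(c1ccc(OCOC)cc1)=CO2 | intermediate (not isolated)
10 | 6-allyl-5-hydroxy-7-(methoxymethoxy)-3-[4-(methoxymethoxy)phenyl]-4H-chromen-4-one | C=CCc1c(OCOC)cc2occ(-c3ccc(OCOC)cc3)c(=O)c2c1O | intermediate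
11 | 6-allyl-5,7-bis(methoxymethoxy)-3-[4-(methoxymethoxy)phenyl]-4H-chromen-4-one | C=CCc1c(OCOC)cc2occ(-c3ccc(OCOC)cc3)c(=O)c2c1OCOC | intermediate
12 | 6-(2,3-dihydroxypropyl)-5,7-bis(methoxymethoxy)-3-[4-(methoxymethoxy)phenyl]-4H-chromen-4-one (diol, racemic) | OCC(O)Cc1c(OCOC)cc2occ(-c3ccc(OCOC)cc3)c(=O)c2c1OCOC | intermediate (not isolated)
13 | 2-{5,7-bis(methoxymethoxy)-3-[4-(methoxymethoxy)phenyl]-4-oxo-4H-chromen-6-yl}acetaldehyde | O=CCc1c(OCOC)cc2occ(-c3ccc(OCOC)cc3)c(=O)c2c1OCOC | intermediate
14 | isopropenylmagnesium bromide (prop-1-en-2-ylmagnesium bromide) | C=C(C)[Mg]Br | starting material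
15 | rac-6-(2-hydroxy-3-methylbut-3-en-1-yl)-5,7-bis(methoxymethoxy)-3-[4-(methoxymethoxy)phenyl]-4H-chromen-4-one (racemic) | C=C(C)C(O)Cc1c(OCOC)cc2occ(-c3ccc(OCOC)cc3)c(=O)c2c1OCOC | intermediate
16 | 5,7-bis(methoxymethoxy)-3-[4-(methoxymethoxy)phenyl]-6-(3-methyl-2-oxobut-3-en-1-yl)-4H-chromen-4-one | C=C(C)C(=O)Cc1c(OCOC)cc2occ(-c3ccc(OCOC)cc3)c(=O)c2c1OCOC | intermediate
17 | 6-[(2S)-2-hydroxy-3-methylbut-3-en-1-yl]-5,7-bis(methoxymethoxy)-3-[4-(methoxymethoxy)phenyl]-4H-chromen-4-one | C=C(C)[C@@H](O)Cc1c(OCOC)cc2occ(-c3ccc(OCOC)cc3)c(=O)c2c1OCOC | intermediate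
18 | 5,7-dihydroxy-6-[(2S)-2-hydroxy-3-methylbut-3-en-1-yl]-3-(4-hydroxyphenyl)-4H-chromen-4-one | C=C(C)[C@@H](O)Cc1c(O)cc2occ(-c3ccc(O)cc3)c(=O)c2c1O | target

## Step count and risks

Total step count: 11.
Longest linear sequence: 11 steps (the route is fully linear, from 1 and 2 to 18).

Three steps most likely to fail:

(1) Step 10, the ketoreductase reduction. The enone is bulky and lipophilic, so the panel may give no enzyme with useful rate or selectivity. The fallback sets out from 11 and comes back at 17, replacing carbonyl reduction by asymmetric epoxidation and epoxide-to-allylic-alcohol isomerisation. Cross-metathesis of 11 with 2-methyl-2-butene (second-generation Grubbs catalyst, CH2Cl2, 40 °C) gives the prenyl compound 5,7-bis(methoxymethoxy)-3-[4-(methoxymethoxy)phenyl]-6-(3-methylbut-2-en-1-yl)-4H-chromen-4-one F1. Shi epoxidation follows with the L-fructose-derived enantiomer of the Shi ketone (1,2:4,5-di-O-isopropylidene-β-L-erythro-2,3-hexodiulo-2,6-pyranose), Oxone (2KHSO5·KHSO4·K2SO4), K2CO3 buffer pH 10.5, MeCN/dimethoxymethane/H2O, 0 °C. The D-series ketone gives the (R)-epoxide from R–CH=CMe2 alkenes, so the L-series ketone is expected to give 6-{[(2S)-3,3-dimethyloxiran-2-yl]methyl}-5,7-bis(methoxymethoxy)-3-[4-(methoxymethoxy)phenyl]-4H-chromen-4-one F2. Et2Al(TMP) (from Et2AlCl and LiTMP; toluene, 0 °C) then removes a methyl hydrogen and opens the tertiary C–O bond. The C–O bond at the stereocentre is not broken, so F2 gives 17 with the (S) configuration retained.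

(2) Step 8, the Grignard addition. The arylacetaldehyde can be enolised by the basic reagent, and the chromone can be attacked if the temperature rises. The fallback sets out from 13 and comes back at 15 with no new intermediate. It replaces the preformed, basic organomagnesium reagent by a Nozaki–Hiyama–Kishi coupling with 2-bromopropene (CrCl2 4 equiv, NiCl2 1 mol%, DMF, rt). The alkenylchromium species made in the flask is non-basic and adds only to aldehydes, so neither enolisation nor chromone attack can compete.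

(3) Step 5, the Claisen rearrangement. At 200 °C some para-Claisen–Cope leakage to C-8 and partial loss of MOM groups are possible. The fallback sets out from 6 and comes back at 10, replacing the sigmatropic shift by halogenation and cross-coupling. Iodination ortho to the free 5-OH with BnMe3N+ ICl2−, CaCO3, CH2Cl2/MeOH, rt gives 5-hydroxy-6-iodo-7-(methoxymethoxy)-3-[4-(methoxymethoxy)phenyl]-4H-chromen-4-one F3; the 6-regiochemistry should be confirmed by HMBC. Stille coupling of F3 with allyltributylstannane (Bu3SnCH2CH=CH2), Pd(PPh3)4, DMF, 95 °C then gives 10.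

## Further compounds

F1 | step 10 | 5,7-bis(methoxymethoxy)-3-[4-(methoxymethoxy)phenyl]-6-(3-methylbut-2-en-1-yl)-4H-chromen-4-one | CC(C)=CCc1c(OCOC)cc2occ(-c3ccc(OCOC)cc3)c(=O)c2c1OCOC
F2 | step 10 | 6-{[(2S)-3,3-dimethyloxiran-2-yl]methyl}-5,7-bis(methoxymethoxy)-3-[4-(methoxymethoxy)phenyl]-4H-chromen-4-one | CC1(C)O[C@H]1Cc1c(OCOC)cc2occ(-c3ccc(OCOC)cc3)c(=O)c2c1OCOC
F0 | step 8 | none | none
F3 | step 5 | 5-hydroxy-6-iodo-7-(methoxymethoxy)-3-[4-(methoxymethoxy)phenyl]-4H-chromen-4-one | Ic1c(OCOC)cc2occ(-c3ccc(OCOC)cc3)c(=O)c2c1O
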